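The data are simulated with made-up constants, noise included.

Start from the invariant: each unit of G charged stands as G, as D or in a pool that no reading shows, so the fraction in the pool is one minus G minus D at any time.

| setting | alpha | eta | north-east | south | north | north-west |
|---|---|---|---|---|---|---|
| G | 20 mM | 20 mM | 20 mM | 20 mM | 20 mM | 20 mM |
| L | 1.5 equiv | 1.5 equiv | 1.50 equiv | 1.50 equiv | 1.50 equiv | 1.50 equiv |
| E | 2 mM | 2 mM | 2.00 mM | 2.00 mM | 2.00 mM | 2.00 mM |
| X | 0.13 mol% | 0.13 mol% | 0.13 mol% | 0.13 mol% | 0.13 mol% | 0.13 mol% |
| Q | 0.47 mol% | 22 mol% | 0.8 mol% | 2.5 mol% | 8 mol% | 25 mol% |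
| remark | run made earlier | run made earlier |  |  |  |  |
| time |  |  | 15 h | 15 h | 15 h | 15 h |

| run | time / h | D / % | G / % |
|---|---|---|---|
| alpha | 2.50 | 1.0 | 46.6 |
| alpha | 5.00 | 1.4 | 34.7 |
| alpha | 8.00 | 2.1 | 31.1 |
| alpha | 10.0 | 4.2 | 31.3 |
| alpha | 12.0 | 4.7 | 31.5 |
| alpha | 15.0 | 4.4 | 32.0 |
| eta | 1.00 | 5.5 | 66.8 |
| eta | 3.00 | 25.3 | 38.2 |
| eta | 5.00 | 45.4 | 24.7 |
| eta | 8.00 | 61.1 | 14.7 |
| eta | 12.0 | 74.7 | 10.1 |
| eta | 15.0 | 81.3 | 6.8 |

(readings scatter by 1 percentage point)

- the numbers in the tables scatter by 1 percentage point (one standard deviation)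
- "hardly changes" means that all values lie within two and a half points (for a concentration: within two and a half percent of the largest)

* amount of D at the end, in percent of the G charged for north-east, south, north, north-west, in this order
* the shape of the row from first to last (hardly changes / rises, then falls / falls, then rises / falls all the way / rises all the way)

Climb the ladder of times, quickest rung first. On the first rung, read alpha: G falls to 31.1% by 8.00 h and still reads 32.0% at 15.0 h, while D reads 4.4%, so treat G and the pool as a pre-equilibrium and divide one by the other, a ratio from which time drops out while the balance holds: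

pool / G = (1 − D − G) / G = 1.99 (alpha, at 15.0 h)

Keep this reading, the pool held per unit of G at balance, as the pool ratio.

On the second rung, take the drain time, the pool at the end of a span divided by the D made per hour over that span:

alpha, over the whole run: 217 h

eta, from 3.00 h to 5.00 h: 2.98 h

In alpha, with Q at 0.47 mol%, the drain time is far longer than the 8.00 h of the first rung, so the balance has time to hold. In eta, with Q at 22 mol%, the drain time is shorter than those hours, so expect the pool to run behind, and the ratio in eta reads lower at its last point, 1.75, though that reading rests on a G of 6.8% with a scatter of 1 percentage point.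

Commit, then, for these charges of G, L, E and X, to a rule that needs no clock, expecting G somewhat above it at high Q:

G = (1 − D) / (1 + pool ratio)

The forecast, on the ground that the “drain rate scales roughly with Q”, gives 8%, 22%, 47% and 85%, a row that rises all the way.

The flasks give 10.2%, 26.6%, 55.5% and 83.0%, a row that rises all the way, from these steps, J being the pool:

    G + X ⇌ X + J (K = 2.20, k = 270 M⁻¹ min⁻¹)
    L + Q + J → Q + D (k = 45.0 M⁻² min⁻¹)
    L + E → Z (k = 0.220 M⁻¹ min⁻¹)

In north, Q stands at 100% of its charge at 15.0 h, with E at 1.23% of its own charge. Put the pool ratio to work on north: from its D the rule gives a G of 14.9%, and the flask holds 15.2%. On north-west, the flask with the most Q, the rule gives 5.69%, and the flask holds more, 6.39%.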